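**Retrosynthetic overview**

- The last two steps only unmask: HF cleavage of the O3 silyl ether, preceded by acidolysis of a 4-methoxybenzyl (PMB) ester on the C1 carboxyl group.
- Key disconnection: both Cβ–C(aryl) bonds. On the cyclohexane ring, the vicinal trans oxygens O4 and O5 each carry an ester that is an acrylate unit O–C(=O)–Cα=Cβ with a 4-hydroxyphenyl ring on Cβ. Cutting both aryl bonds leaves a 4,5-diacrylate and two molecules of 4-iodophenol, so the crowded O4 only has to accept the small acryloyl group (twofold Mizoroki–Heck arylation).
- The diacrylate comes from acryloylation of PMB 3-O-silylquinate, which comes from hydroxide opening and carboxylate alkylation of 3-O-silyl-1,5-quinide, itself made from (−)-quinic acid by lactonisation and O3 silylation.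
- Ring order: no carbocycle or arene is built. The cyclohexane and its four stereocentres come from quinic acid, and both benzene rings arrive intact with 4-iodophenol. The only ring formed is the temporary 1,5-lactone (step 1), which tells O3 from O5 and is opened again in step 3.

Key step: step 5

Remark: IUPAC quinic acid numbering is used (O3 is cis to O4 and to the 1-OH; O5 is trans to O4 and closes the 1,5-lactone), and the target has its free secondary hydroxyl on C3. The carboxyl group is carried through the key step as its PMB ester, because a free acid next to a free 5-OH cannot be acryloylated without mixed-anhydride formation and re-lactonisation.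

**Route**

Step 1
Reactants: 1 (−)-quinic acid, (1S,3R,4S,5R)-1,3,4,5-tetrahydroxycyclohexane-1-carboxylic acid
Product: 2 1,5-quinide, (1S,3R,4R,5R)-1,3,4-trihydroxy-6-oxabicyclo[3.2.1]octan-7-one
Conditions: TsOH·H2O (cat.), toluene/DMF, reflux, Dean–Stark
Reagents that add atoms: none
Why: Acid-catalysed lactonisation (intramolecular Fischer esterification): in the inverted chair the carboxyl group and the cis 5-OH are 1,3-diaxial and close the bicyclic γ-lactone while water leaves azeotropically; no stereocentre is touched, and the 3-OH, on the opposite face to the carboxyl group, cannot lactonise.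

Step 2
Reactants: 2 1,5-quinide; 3 tert-butyldimethylsilyl chloride (TBSCl)
Product: 4 3-O-(tert-butyldimethylsilyl)-1,5-quinide (silyl ether on the equatorial O3; 1-OH and 4-OH free; stereocentres as in 2)
Conditions: TBSCl (1.1 equiv), imidazole, DMF, 0 °C
Reagents that add atoms: tert-butyldimethylsilyl chloride, CC(C)(C)[Si](C)(C)Cl
Why: Regioselective silyl ether formation under imidazole catalysis: in the rigid lactone the 3-OH is the only equatorial secondary hydroxyl, the 4-OH is axial beside the lactone bridge and the 1-OH is tertiary, so one equivalent of the bulky chlorosilane should go to O3.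

Step 3
Reactants: 4 3-O-(tert-butyldimethylsilyl)-1,5-quinide; 5 4-methoxybenzyl chloride (PMBCl)
Product: 7 4-methoxybenzyl 3-O-(tert-butyldimethylsilyl)quinate (1-, 4- and 5-OH free; stereocentres as in quinic acid), via lithium 3-O-(tert-butyldimethylsilyl)quinate 6 (not isolated)
Conditions: LiOH·H2O (1.0 equiv), THF/H2O, 0 °C; evaporate; then PMBCl, Bu4NI (cat.), DMF, rt
Reagents that add atoms: lithium hydroxide, [Li+].[OH-]; 4-methoxybenzyl chloride, COc1ccc(CCl)cc1
Why: Saponification of the strained bicyclic lactone by one equivalent of hydroxide, then SN2 O-alkylation of the carboxylate by the benzylic chloride under iodide catalysis, which leaves the neutral hydroxyls alone; the hydroxide is used up as the lactone opens, so the time in which an O4 alkoxide could take over the silyl group is short, and no stereocentre is touched.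

Step 4
Reactants: 7 4-methoxybenzyl 3-O-(tert-butyldimethylsilyl)quinate; 8 acryloyl chloride
Product: 9 4-methoxybenzyl 4,5-di-O-acryloyl-3-O-(tert-butyldimethylsilyl)quinate (1-OH free)
Conditions: acryloyl chloride (3 equiv), Et3N, DMAP (cat.), BHT (trace), CH2Cl2, −20 to 0 °C
Reagents that add atoms: acryloyl chloride, C=CC(=O)Cl
Why: DMAP-catalysed O-acylation with an acid chloride: the equatorial 5-OH and the more hindered equatorial 4-OH beside the axial silyl ether are both secondary and within reach of the small acryloyl group, whereas the tertiary 1-OH next to the ester carbonyl should stay free at low temperature with a limited excess of reagent.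

Step 5
Reactants: 9 4-methoxybenzyl 4,5-di-O-acryloyl-3-O-(tert-butyldimethylsilyl)quinate; 10 4-iodophenol
Product: 11 4-methoxybenzyl ester of the 3-O-(tert-butyldimethylsilyl) derivative of the target
Conditions: 4-iodophenol (2.6 equiv), Pd(OAc)2 (10 mol %), NaHCO3, Bu4NCl, DMF, 60 °C, Ar
Reagents that add atoms: 4-iodophenol, Oc1ccc(I)cc1
Why: Palladium diacetate (divalent palladium) is reduced in the flask to zerovalent palladium, kept in solution by chloride from Bu4NCl; it adds oxidatively to the C–I bond of 10, the arylpalladium species binds an acrylate C=C, syn-carbopalladation puts the aryl group on the unsubstituted Cβ, syn β-hydride elimination releases the (E)-cinnamate, and NaHCO3 takes up HI to return zerovalent palladium, after which the cycle repeats on the second acrylate. The closest known reaction type is the Mizoroki–Heck arylation of acrylate esters with aryl iodides under ligand-free phase-transfer (Jeffery) conditions, unprotected iodophenols included. No ring is closed and no stereocentre is formed; the four ring stereocentres of 9 are remote spectators. The step needs β-regiochemistry and E geometry, which the polarised monosubstituted acrylate and the syn-elimination geometry (aryl and ester anti) secure, and chemoselectivity for C–I over O–H, the PMB ester and the silyl ether, which the mild bicarbonate base secures. Acyl migration from O4 to O3 in the basic medium is excluded because O3 is silylated, and a second arylation at Cβ is held back because the cinnamate formed is a much poorer Heck acceptor than an acrylate.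

Step 6
Reactants: 11 4-methoxybenzyl ester of the 3-O-(tert-butyldimethylsilyl) derivative of the target
Product: 12 3-O-(tert-butyldimethylsilyl) derivative of the target
Conditions: TFA/CH2Cl2 (1:9), anisole (10 equiv), 0 °C
Reagents that add atoms: none
Why: Acidolysis of a 4-methoxybenzyl ester: protonation and loss of the stabilised 4-methoxybenzyl cation, which the excess anisole traps by Friedel–Crafts alkylation before it can reach the phenol rings; cinnamate esters and alkenes are inert to dilute TFA, and any silyl ether lost here is removed in step 7 anyway.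

Step 7
Reactants: 12 3-O-(tert-butyldimethylsilyl) derivative of the target
Product: 13 target
Conditions: 48% aq. HF, MeCN, 0 °C to rt
Reagents that add atoms: none
Why: Fluoride-mediated cleavage of a silyl ether under acidic conditions, driven by Si–F bond formation; acyl migration between vicinal hydroxyls is base-catalysed, so the acidic medium should leave the 4- and 5-esters in place once the 3-OH is free, and the alkenes keep their E geometry.

**Compound list**

1 | (−)-quinic acid | O[C@@H]1[C@H](O)C[C@@](O)(C(=O)O)C[C@H]1O | starting material
2 | 1,5-quinide (quinic acid 1,5-lactone) | O[C@@H]1[C@H](O)C[C@]2(O)C[C@H]1OC2=O | intermediate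
3 | tert-butyldimethylsilyl chloride | CC(C)(C)[Si](C)(C)Cl | starting material
4 | 3-O-(tert-butyldimethylsilyl)-1,5-quinide | O[C@@H]1[C@H](O[Si](C)(C)C(C)(C)C)C[C@]2(O)C[C@H]1OC2=O | intermediate
5 | 4-methoxybenzyl chloride | COc1ccc(CCl)cc1 | starting material
6 | lithium 3-O-(tert-butyldimethylsilyl)quinate | O[C@@H]1[C@H](O[Si](C)(C)C(C)(C)C)C[C@@](O)(C(=O)[O-])C[C@H]1O.[Li+] | intermediate
7 | 4-methoxybenzyl 3-O-(tert-butyldimethylsilyl)quinate | O[C@@H]1[C@H](O[Si](C)(C)C(C)(C)C)C[C@@](O)(C(=O)OCc2ccc(OC)cc2)C[C@H]1O | intermediate
8 | acryloyl chloride | C=CC(=O)Cl | starting material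
9 | 4-methoxybenzyl 4,5-di-O-acryloyl-3-O-(tert-butyldimethylsilyl)quinate | C=CC(=O)O[C@@H]1[C@H](O[Si](C)(C)C(C)(C)C)C[C@@](O)(C(=O)OCc2ccc(OC)cc2)C[C@H]1OC(=O)C=C | intermediate
10 | 4-iodophenol | Oc1ccc(I)cc1 | starting material
11 | 4-methoxybenzyl ester of the 3-O-(tert-butyldimethylsilyl) derivative of the target | O=C(/C=C/c1ccc(O)cc1)O[C@@H]1[C@H](O[Si](C)(C)C(C)(C)C)C[C@@](O)(C(=O)OCc2ccc(OC)cc2)C[C@H]1OC(=O)/C=C/c1ccc(O)cc1 | intermediate
12 | 3-O-(tert-butyldimethylsilyl) derivative of the target | O=C(/C=C/c1ccc(O)cc1)O[C@@H]1[C@H](O[Si](C)(C)C(C)(C)C)C[C@@](O)(C(=O)O)C[C@H]1OC(=O)/C=C/c1ccc(O)cc1 | intermediate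
13 | target | O=C(/C=C/c1ccc(O)cc1)O[C@@H]1[C@H](O)C[C@@](O)(C(=O)O)C[C@H]1OC(=O)/C=C/c1ccc(O)cc1 | target

**Step count**

Total steps: 7. Longest linear sequence: 7 steps (1 to 13).

**Steps most likely to fail**

1. Step 5 (double Heck arylation). The catalytic cycle may stop after the first arylation: the electron-rich iodophenol adds slowly to zerovalent palladium, ligand-free palladium can aggregate to inactive metal, and phenoxide may add in conjugate fashion to the remaining acrylate. The fallback builds the Cα=Cβ bonds by Knoevenagel–Doebner condensation instead. It sets out from diol 7: heating with Meldrum's acid (2,2-dimethyl-1,3-dioxane-4,6-dione) in toluene at about 90 °C should open the dioxanedione at O4 and O5 with loss of acetone and give 4-methoxybenzyl 4,5-bis-O-(carboxyacetyl)-3-O-(tert-butyldimethylsilyl)quinate F1. Condensation of F1 with 4-hydroxybenzaldehyde (pyridine, piperidine cat., 40 °C) with decarboxylation should give the two (E)-cinnamates, and the fallback comes back to the route at 11.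

2. Step 3 (lactone opening and esterification). While hydroxide is present the silyl group may move from the axial O3 to the neighbouring equatorial O4, or the lactone may close again during concentration and alkylation. The fallback blocks O3 with an ether that cannot migrate and sets out from quinide 2.
   - Bu2SnO in refluxing toluene (Dean–Stark) should give 3,4-O-dibutylstannylene-1,5-quinide F2.
   - PMBCl with Bu4NI (cat.) should alkylate its equatorial oxygen to give 3-O-(4-methoxybenzyl)-1,5-quinide F3.
   - LiOH opening as in step 3 gives lithium 3-O-(4-methoxybenzyl)quinate F4, and PMBCl then gives 4-methoxybenzyl 3-O-(4-methoxybenzyl)quinate F5.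
   - Acryloylation as in step 4 gives 4-methoxybenzyl 4,5-di-O-acryloyl-3-O-(4-methoxybenzyl)quinate F6.
   - The Heck coupling of step 5 gives F7, the 4-methoxybenzyl ester of the 3-O-(4-methoxybenzyl) derivative of the target.
   - TFA/anisole in CH2Cl2 removes the PMB ester and the PMB ether together, so the fallback comes back at the target 13 and the HF step is no longer needed.

3. Step 4 (diacryloylation). Amine-triggered oligomerisation and conjugate addition may use up the acryloyl chloride before the hindered O4 is esterified, and forcing the reaction may begin to acylate the tertiary O1. The fallback carries the acrylate in masked form and sets out from diol 7: 3-chloropropanoyl chloride with pyridine in CH2Cl2 should give 4-methoxybenzyl 4,5-bis-O-(3-chloropropanoyl)-3-O-(tert-butyldimethylsilyl)quinate F8. Et3N in CH2Cl2 at rt then eliminates HCl from both chains, and the fallback comes back to the route at 9.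

Further compounds
F1 | step 5 | 4-methoxybenzyl 4,5-bis-O-(carboxyacetyl)-3-O-(tert-butyldimethylsilyl)quinate | O=C(O)CC(=O)O[C@@H]1[C@H](O[Si](C)(C)C(C)(C)C)C[C@@](O)(C(=O)OCc2ccc(OC)cc2)C[C@H]1OC(=O)CC(=O)O
F2 | step 3 | 3,4-O-dibutylstannylene-1,5-quinide | CCCC[Sn]1(CCCC)O[C@@H]2[C@H](O1)C[C@]3(O)C[C@H]2OC3=O
F3 | step 3 | 3-O-(4-methoxybenzyl)-1,5-quinide | O[C@@H]1[C@H](OCc2ccc(OC)cc2)C[C@]3(O)C[C@H]1OC3=O
F4 | step 3 | lithium 3-O-(4-methoxybenzyl)quinate | O[C@@H]1[C@H](OCc2ccc(OC)cc2)C[C@@](O)(C(=O)[O-])C[C@H]1O.[Li+]
F5 | step 3 | 4-methoxybenzyl 3-O-(4-methoxybenzyl)quinate | O[C@@H]1[C@H](OCc2ccc(OC)cc2)C[C@@](O)(C(=O)OCc2ccc(OC)cc2)C[C@H]1O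
F6 | step 3 | 4-methoxybenzyl 4,5-di-O-acryloyl-3-O-(4-methoxybenzyl)quinate | C=CC(=O)O[C@@H]1[C@H](OCc2ccc(OC)cc2)C[C@@](O)(C(=O)OCc2ccc(OC)cc2)C[C@H]1OC(=O)C=C
F7 | step 3 | 4-methoxybenzyl ester of the 3-O-(4-methoxybenzyl) derivative of the target | O=C(/C=C/c1ccc(O)cc1)O[C@@H]1[C@H](OCc2ccc(OC)cc2)C[C@@](O)(C(=O)OCc2ccc(OC)cc2)C[C@H]1OC(=O)/C=C/c1ccc(O)cc1
F8 | step 4 | 4-methoxybenzyl 4,5-bis-O-(3-chloropropanoyl)-3-O-(tert-butyldimethylsilyl)quinate | O=C(CCCl)O[C@@H]1[C@H](O[Si](C)(C)C(C)(C)C)C[C@@](O)(C(=O)OCc2ccc(OC)cc2)C[C@H]1OC(=O)CCCl
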